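In ring B the carboxyl carbon C1 lies between the methoxy-bearing C2 and the pentyl-bearing C6, and the acylated oxygen is on C4. This 2,4-dioxygen/6-alkyl pattern is that of 4-hydroxy-6-pentyl-2-pyrone, so ring B is grown from that pyrone by exchanging its ring oxygen for C1. The precursor is the 4-benzyloxy-2-methoxy-6-pentylpyrylium salt. In one operation the silyl ketene acetal of tert-butyl acetate adds at C6, the ring opens, and base recloses it around the acetate carbon, forming C1–C6 and C1–C2 and leaving O2 free and O4 benzylated. Methylation, debenzylation and esterification with protected ring A acid from olivetol complete the depside.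

Key step: step 4

Assumption: pyrone 1 is taken as purchasable (it is the 6-pentyl homologue of triacetic acid lactone).

Step 1
Reactants: 1 4-hydroxy-6-pentyl-2H-pyran-2-one + 2 benzyl bromide
Product: 3 4-(benzyloxy)-6-pentyl-2H-pyran-2-one
Conditions: K2CO3, DMF, rt → 50 °C
Reagents that add atoms: none
Why: Williamson-type O-alkylation, in which K2CO3 fully ionises the vinylogous acid and the pyronate should react with benzyl bromide in DMF mainly at the hard O4 terminus, leaving lactone and pentyl chain untouched.

Step 2
Reactants: 3 4-(benzyloxy)-6-pentyl-2H-pyran-2-one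
Product: 4 4-(benzyloxy)-2-methoxy-6-pentylpyrylium tetrafluoroborate
Conditions: Me3OBF4 (1.1 equiv), CH2Cl2, rt; Et2O
Reagents that add atoms: trimethyloxonium tetrafluoroborate, C[O+](C)C.F[B-](F)(F)F
Why: Meerwein O-methylation of the lactone carbonyl oxygen, the most basic site of a 4-alkoxy-2-pyrone, should give the aromatic 2,4-dialkoxypyrylium cation as with 4-methoxy-2-pyrones; a slight excess of oxonium salt leaves no free pyrone to accept a benzyl group from the product, which is precipitated with ether and used fresh.

Step 3
Reactants: 5 tert-butyl acetate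
Product: 7 1-tert-butoxy-1-(trimethylsilyloxy)ethene, via lithium ester enolate 6 (not isolated)
Conditions: LiN(iPr)2, THF, −78 °C; Me3SiCl, −78 °C → rt; distillation
Reagents that add atoms: chlorotrimethylsilane, C[Si](C)(C)Cl
Why: Kinetic ester enolisation and O-silylation of the lithium enolate is the standard silyl ketene acetal synthesis, the tert-butyl group suppressing Claisen self-condensation and C-silylation.

Step 4
Reactants: 4 4-(benzyloxy)-2-methoxy-6-pentylpyrylium tetrafluoroborate + 7 1-tert-butoxy-1-(trimethylsilyloxy)ethene
Product: 10 tert-butyl 4-(benzyloxy)-2-hydroxy-6-pentylbenzoate, via 2H-pyran adduct 8 (not isolated), via dienoate diester 9 (not isolated)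
Conditions: CH2Cl2, −78 → −20 °C; then DBU, −20 °C → rt; aq. NH4Cl
Reagents that add atoms: none
Why: Proposed new method: the neutral silyl ketene acetal 7 should add in a Mukaiyama-type step to C6 of cation 4, the one α/γ position without an alkoxy donor, with fluoride from BF4− taking the silyl group, and the 2H-pyran 8 (a cyclic ketene acetal, racemic at a transient quaternary carbon) should open at once by oxa-6π electrocyclic cleavage of its O–C6 bond to the conjugated methyl ester 9, which erases that centre so that no stereocentre remains. DBU then removes a proton from the CH2CO2tBu arm, activated both as an ester α-position and as the terminus of the dienoate, and the extended enolate attacks the methyl ester carbon (old pyrylium C2) in a 6-exo-trig Claisen (Dieckmann-type) closure; loss of methoxide and tautomerisation give the phenol, the acetate carbon becoming C1 and the new bonds being C1–C6 and C1–C2 of ring B. The nearest known chemistry is the pyrylium-to-benzene ring transformation with carbon nucleophiles (α-addition, ring opening, aldol or Claisen reclosure) together with base-induced pyrone-to-resorcylate conversions, neither of which has been shown for a 2,4-dialkoxypyrylium salt and a silyl ketene acetal. The step needs addition at an α-carbon rather than C4 and no proton loss from the pentyl α-CH2: a base-free silyl nucleophile at low temperature serves the second, the alkoxy donors on C2 and C4 should steer attack to C6, the central C=C of 9 is born cis from the ring, and the geometry of the other C=C can equilibrate through the extended enolate so that the arm reaches the ester. Addition at C2 would not be lost either, since that adduct opens to a pentyl ketone and closes by aldol condensation to the 2-methoxy arene 11, the product of step 5. Because methoxide is the leaving group, the oxygen left on C2 is the old ring oxygen, now a free hydroxyl, whereas O4 keeps its benzyl group, so the methyl and the acyl group each find their own oxygen later.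

Step 5
Reactants: 10 tert-butyl 4-(benzyloxy)-2-hydroxy-6-pentylbenzoate
Product: 11 tert-butyl 4-(benzyloxy)-2-methoxy-6-pentylbenzoate
Conditions: MeI, K2CO3, DMF, 40 °C
Reagents that add atoms: iodomethane, CI
Why: Williamson O-methylation of the only acidic site, the hydrogen-bonded salicylate hydroxyl, which K2CO3 in warm DMF deprotonates readily while the hindered tert-butyl ester and the benzyl ether are inert.

Step 6
Reactants: 11 tert-butyl 4-(benzyloxy)-2-methoxy-6-pentylbenzoate
Product: 12 tert-butyl 4-hydroxy-2-methoxy-6-pentylbenzoate
Conditions: H2 (1 atm), 10% Pd/C, EtOAc, rt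
Reagents that add atoms: none
Why: Heterogeneous catalytic hydrogenolysis of the benzylic C–O bond frees O4 alone, since tert-butyl ester, aryl methyl ether and the arene are not reduced over Pd/C at 1 atm.

Step 7
Reactants: 13 olivetol (5-pentylbenzene-1,3-diol)
Product: 15 2,4-dihydroxy-6-pentylbenzaldehyde, via aryl iminium chloride 14 (not isolated)
Conditions: POCl3, DMF, 0 °C → rt; H2O, 50 °C
Reagents that add atoms: N,N-dimethylformamide, CN(C)C=O; water, O
Why: Vilsmeier–Haack formylation of the resorcinol ring at the carbon ortho to one hydroxyl, para to the other and next to the pentyl chain, the usual site for 5-alkylresorcinols, followed by hydrolysis of iminium salt 14.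

Step 8
Reactants: 15 2,4-dihydroxy-6-pentylbenzaldehyde + 2 benzyl bromide
Product: 16 2,4-bis(benzyloxy)-6-pentylbenzaldehyde
Conditions: 2 (2.5 equiv in all), K2CO3 (3 equiv), DMF, 60 °C
Reagents that add atoms: benzyl bromide, BrCc1ccccc1
Why: Double Williamson benzylation that consumes two molecules of benzyl bromide (one entered as reactant 2, the second as the atom-supplying reagent), the free 4-OH reacting first and the aldehyde-chelated 2-OH following on warming with the excess halide, there being no other nucleophilic site.

Step 9
Reactants: 16 2,4-bis(benzyloxy)-6-pentylbenzaldehyde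
Product: 17 2,4-bis(benzyloxy)-6-pentylbenzoic acid
Conditions: NaClO2, NaH2PO4, 2-methyl-2-butene, t-BuOH/THF/H2O, rt
Reagents that add atoms: sodium chlorite, [Na+].[O-]Cl=O
Why: Pinnick (chlorite) oxidation takes the hindered, electron-rich aryl aldehyde to the acid under buffered conditions that spare benzyl ethers, 2-methyl-2-butene removing the hypochlorous acid that could chlorinate the ring.

Step 10
Reactants: 17 2,4-bis(benzyloxy)-6-pentylbenzoic acid + 12 tert-butyl 4-hydroxy-2-methoxy-6-pentylbenzoate
Product: 19 tert-butyl 4-{[2,4-bis(benzyloxy)-6-pentylbenzoyl]oxy}-2-methoxy-6-pentylbenzoate, via acid chloride 18 (not isolated)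
Conditions: (COCl)2, cat. DMF, CH2Cl2, 0 °C → rt, evaporate; then 12, Et3N, cat. DMAP, CH2Cl2, 0 °C → rt
Reagents that add atoms: none
Why: Acid chloride formation followed by DMAP-catalysed nucleophilic acyl substitution on the single free hydroxyl of 12, the acyl chloride/acylpyridinium being reactive enough to overcome the two ortho substituents of the ring A acid while the amine base keeps the tert-butyl ester safe from HCl.

Step 11
Reactants: 19 tert-butyl 4-{[2,4-bis(benzyloxy)-6-pentylbenzoyl]oxy}-2-methoxy-6-pentylbenzoate
Product: 20 4-{[2,4-bis(benzyloxy)-6-pentylbenzoyl]oxy}-2-methoxy-6-pentylbenzoic acid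
Conditions: CF3CO2H/CH2Cl2 (1:4), 0 °C → rt
Reagents that add atoms: none
Why: Acidolysis of the tert-butyl ester by alkyl–oxygen cleavage (tert-butyl cation lost as isobutene) should leave aryl ester, benzyl ethers and methyl ether intact, and is placed before debenzylation so that no free resorcinol ring meets the tert-butyl cation.

Step 12
Reactants: 20 4-{[2,4-bis(benzyloxy)-6-pentylbenzoyl]oxy}-2-methoxy-6-pentylbenzoic acid
Product: 21 4-[(2,4-dihydroxy-6-pentylbenzoyl)oxy]-2-methoxy-6-pentylbenzoic acid (target)
Conditions: H2 (1 atm), 10% Pd/C, EtOAc, rt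
Reagents that add atoms: none
Why: Hydrogenolysis of both benzyl aryl ethers over Pd/C under neutral conditions should free the ring A hydroxyls without touching the depside ester, the methyl ether or the acid, so the last step needs only filtration and crystallisation.

Compound list
1 | 4-hydroxy-6-pentyl-2H-pyran-2-one | CCCCCC1=CC(O)=CC(=O)O1 | starting material
2 | benzyl bromide | BrCc1ccccc1 | starting material
3 | 4-(benzyloxy)-6-pentyl-2H-pyran-2-one | CCCCCC1=CC(OCc2ccccc2)=CC(=O)O1 | intermediate
4 | 4-(benzyloxy)-2-methoxy-6-pentylpyrylium tetrafluoroborate | CCCCCc1cc(OCc2ccccc2)cc(OC)[o+]1.F[B-](F)(F)F | intermediate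
5 | tert-butyl acetate | CC(=O)OC(C)(C)C | starting material
6 | lithium 1-tert-butoxyethen-1-olate (lithium enolate of 5) | [Li+].[O-]C(=C)OC(C)(C)C | intermediate (not isolated)
7 | 1-tert-butoxy-1-(trimethylsilyloxy)ethene | C=C(OC(C)(C)C)O[Si](C)(C)C | intermediate
8 | tert-butyl 2-[4-(benzyloxy)-6-methoxy-2-pentyl-2H-pyran-2-yl]acetate (racemic) | CCCCCC1(CC(=O)OC(C)(C)C)C=C(OCc2ccccc2)C=C(OC)O1 | intermediate (not isolated)
9 | 7-tert-butyl 1-methyl (2E)-3-(benzyloxy)-5-pentylhepta-2,4-dienedioate (C4=C5 geometry not fixed) | COC(=O)/C=C(OCc1ccccc1)\C=C(CCCCC)CC(=O)OC(C)(C)C | intermediate (not isolated)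
10 | tert-butyl 4-(benzyloxy)-2-hydroxy-6-pentylbenzoate | CCCCCc1cc(OCc2ccccc2)cc(O)c1C(=O)OC(C)(C)C | intermediate
11 | tert-butyl 4-(benzyloxy)-2-methoxy-6-pentylbenzoate | CCCCCc1cc(OCc2ccccc2)cc(OC)c1C(=O)OC(C)(C)C | intermediate
12 | tert-butyl 4-hydroxy-2-methoxy-6-pentylbenzoate | CCCCCc1cc(O)cc(OC)c1C(=O)OC(C)(C)C | intermediate
13 | olivetol (5-pentylbenzene-1,3-diol) | CCCCCc1cc(O)cc(O)c1 | starting material
14 | N-[(2,4-dihydroxy-6-pentylphenyl)methylidene]-N-methylmethanaminium chloride | CCCCCc1cc(O)cc(O)c1C=[N+](C)C.[Cl-] | intermediate (not isolated)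
15 | 2,4-dihydroxy-6-pentylbenzaldehyde | CCCCCc1cc(O)cc(O)c1C=O | intermediate
16 | 2,4-bis(benzyloxy)-6-pentylbenzaldehyde | CCCCCc1cc(OCc2ccccc2)cc(OCc2ccccc2)c1C=O | intermediate
17 | 2,4-bis(benzyloxy)-6-pentylbenzoic acid | CCCCCc1cc(OCc2ccccc2)cc(OCc2ccccc2)c1C(=O)O | intermediate
18 | 2,4-bis(benzyloxy)-6-pentylbenzoyl chloride | CCCCCc1cc(OCc2ccccc2)cc(OCc2ccccc2)c1C(=O)Cl | intermediate (not isolated)
19 | tert-butyl 4-{[2,4-bis(benzyloxy)-6-pentylbenzoyl]oxy}-2-methoxy-6-pentylbenzoate | CCCCCc1cc(OCc2ccccc2)cc(OCc2ccccc2)c1C(=O)Oc1cc(CCCCC)c(C(=O)OC(C)(C)C)c(OC)c1 | intermediate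
20 | 4-{[2,4-bis(benzyloxy)-6-pentylbenzoyl]oxy}-2-methoxy-6-pentylbenzoic acid | CCCCCc1cc(OCc2ccccc2)cc(OCc2ccccc2)c1C(=O)Oc1cc(CCCCC)c(C(=O)O)c(OC)c1 | intermediate
21 | 4-[(2,4-dihydroxy-6-pentylbenzoyl)oxy]-2-methoxy-6-pentylbenzoic acid | CCCCCc1cc(O)cc(O)c1C(=O)Oc1cc(CCCCC)c(C(=O)O)c(OC)c1 | target

Total step count: 12.
Longest linear sequence: 8 steps (steps 1, 2, 4, 5, 6, 10, 11, 12, from pyrone 1 to target 21).

Steps most likely to fail

1. Step 4 (proposed new method). The carbon nucleophile may add at C4 and then expel benzyl alcohol to give a 4-ylidene-4H-pyran. It may instead take a benzyl or methyl group from the oxonium-type oxygens, returning pyrones. The cation may lose a proton from the pentyl α-CH2 before it is attacked, or the closure may stall if the arm enolate does not form cleanly. The fallback uses known chemistry only and takes ring B from the olivetol branch. It sets out from aldehyde 15. Selective benzylation of the non-chelated 4-hydroxyl (1 equiv of 2, KHCO3, MeCN) should give 4-(benzyloxy)-2-hydroxy-6-pentylbenzaldehyde F1. Methylation of the chelated 2-hydroxyl (MeI, K2CO3, DMF) should give 4-(benzyloxy)-2-methoxy-6-pentylbenzaldehyde F2. Chlorite oxidation as in step 9 should give 4-(benzyloxy)-2-methoxy-6-pentylbenzoic acid F3. O-tert-butylation of the hindered acid through its carboxylate oxygen (tert-butyl 2,2,2-trichloroacetimidate, cat. BF3·OEt2, CH2Cl2) comes back to the route at 11.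

2. Step 10. Acyl transfer from the doubly ortho-substituted acid chloride to the ester-deactivated phenol may be slow, so that hydrolysis of the acyl donor or acid-induced loss of the tert-butyl group competes. The fallback sets out from 17 (with 12) and uses no acyl halide. Trifluoroacetic anhydride in dilute toluene at rt should convert 17 into 2,4-bis(benzyloxy)-6-pentylbenzoic trifluoroacetic anhydride F4, an acylium-like donor that esterifies phenols directly (the classical depside coupling). It comes back to the route at 19. Any tert-butyl ester cleaved after the coupling simply arrives at 20 one step early.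

3. Step 1. Benzylation of the ambident pyronate may go to C3 or to the lactone oxygen as well as to O4, costing material and complicating purification. The fallback sets out from 1 and is a Mitsunobu etherification with benzyl alcohol (PPh3, diisopropyl azodicarboxylate, THF). The pyrone serves as the acid partner and is alkylated on O4 through an alkoxyphosphonium ion, not through the free enolate. It comes back to the route at 3 and makes no further compound (entry F0).

Further compounds
F1 | step 4 | 4-(benzyloxy)-2-hydroxy-6-pentylbenzaldehyde | CCCCCc1cc(OCc2ccccc2)cc(O)c1C=O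
F2 | step 4 | 4-(benzyloxy)-2-methoxy-6-pentylbenzaldehyde | CCCCCc1cc(OCc2ccccc2)cc(OC)c1C=O
F3 | step 4 | 4-(benzyloxy)-2-methoxy-6-pentylbenzoic acid | CCCCCc1cc(OCc2ccccc2)cc(OC)c1C(=O)O
F4 | step 10 | 2,4-bis(benzyloxy)-6-pentylbenzoic trifluoroacetic anhydride | CCCCCc1cc(OCc2ccccc2)cc(OCc2ccccc2)c1C(=O)OC(=O)C(F)(F)F
F0 | step 1 | none | none
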